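**A direct plan and its weak points**

A direct plan would make the tris-TIPS stilbene A1 (ring C with its 2-OH free, ring D, and the olefin between them) by a four-step Wittig sequence.
It would then add 4-bromoresorcinol A2 across that olefin under a chiral Brønsted acid to give the triarylethane bromide A3, cap the three new phenols, attach the stilbene arm by a Heck reaction with styrene A4, and remove eight silyl ethers.
- Weak point 1, the acid-catalysed hydroarylation of A1 that sets the only stereocentre: protonation of a stilbene to a reactive cation has no close precedent, A1 can dimerise, and the same acid can ionise the electron-rich product A3 again and erode its configuration.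
- Weak point 2, the run-up and protecting-group traffic: four linear steps for the simple stilbene A1, then a silylation that builds nothing, with two silyl families and eight silyl ethers in all.
- Weak point 3, the late Heck coupling: it must occur at an electron-rich aryl bromide flanked by a bulky silyl ether, and is followed by an eightfold desilylation of an air- and light-sensitive stilbene polyphenol.

**Retrosynthetic overview of the new route**

Ring A is the 3,5-dihydroxyphenyl of the stilbene, ring B the central 4,6-disubstituted resorcinol, ring C the 2,4-dihydroxyphenyl on the stereocentre, ring D the 3,5-dihydroxyphenyl on CH2.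
The feature used is the sp3 pair C*H–CH2 that joins rings B, C and D (a 1,1,2-triarylethane); it is read as a vinyl group on ring B plus two aryl halides.
Key disconnection: C*–C1(ring C) and CH2–B are formed together in a three-component enantioselective Cu/Pd arylboration of the ring B vinyl group, with the ring C iodide and B2pin2; CH2–C1(ring D) then follows by B-alkyl Suzuki coupling.
No ring is formed: four catalogue benzene rings are joined in the order A+B (olefination), vinyl, C (key step), D, and the eight methyl ethers are bought in and leave together at the end.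
This avoids the weak points: no acid or cation at the stereocentre, the catalyst tells aryl from CH2B and never compares the two resorcinol rings, the stilbene is made first so there is no late Heck, and there are no protection steps.

Key step: step 3

Assumption: the (R)-sulfoxide-phosphine ligand is written as the enantiomer expected to give (S)-7; if the sense of induction on this substrate were the opposite, the (S)-ligand would be used with no other change.

**Route**

Step 1
Reactants: 1 5-bromo-2,4-dimethoxybenzaldehyde, 2 diethyl (3,5-dimethoxybenzyl)phosphonate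
Product: 4 (E)-1-bromo-2,4-dimethoxy-5-[2-(3,5-dimethoxyphenyl)ethenyl]benzene, via potassium phosphonate carbanion 3 (not isolated)
Conditions: 2 (1.1 equiv), KOt-Bu (1.2 equiv), THF, 0 °C; then 1, 0 °C to rt
Reagents that add atoms: none
Why: Horner-Wadsworth-Emmons olefination of the non-enolisable aldehyde 1 with the benzylic phosphonate carbanion 3 should give the E-stilbene selectively, and the aryl bromide is inert to the base.

Step 2
Reactants: 4 (E)-1-bromo-2,4-dimethoxy-5-[2-(3,5-dimethoxyphenyl)ethenyl]benzene
Product: 5 1-ethenyl-2,4-dimethoxy-5-[(E)-2-(3,5-dimethoxyphenyl)ethenyl]benzene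
Conditions: vinylboronic acid pinacol ester (1.5 equiv), Pd(dppf)Cl2 (3 mol %), K2CO3 (3 equiv), 1,4-dioxane/H2O (4:1), BHT (trace), 85 °C, Ar
Reagents that add atoms: vinylboronic acid pinacol ester, C=CB1OC(C)(C)C(C)(C)O1
Why: Suzuki-Miyaura vinylation of the electron-rich aryl bromide should be fast with the dppf-ligated palladium catalyst, the internal E-stilbene is a poor Heck acceptor by comparison, and BHT keeps the divinyl arene from polymerising.

Step 3
Reactants: 5 1-ethenyl-2,4-dimethoxy-5-[(E)-2-(3,5-dimethoxyphenyl)ethenyl]benzene, 6 1-iodo-2,4-dimethoxybenzene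
Product: 7 2-[(2S)-2-(2,4-dimethoxyphenyl)-2-{2,4-dimethoxy-5-[(E)-2-(3,5-dimethoxyphenyl)ethenyl]phenyl}ethyl]-4,4,5,5-tetramethyl-1,3,2-dioxaborolane
Conditions: 6 (1.5 equiv), B2pin2 (1.5 equiv), CuCl (10 mol %), (R)-[2-(tert-butylsulfinyl)phenyl]diphenylphosphine (12 mol %), Pd(dppf)Cl2 (5 mol %), KOt-Bu (1.5 equiv), THF, 0 °C to rt, Ar
Reagents that add atoms: bis(pinacolato)diboron, CC1(C)OB(OC1(C)C)B1OC(C)(C)C(C)(C)O1
Why: The ligated copper tert-butoxide is borylated by B2pin2, the copper boryl adds syn across the terminal vinyl group of 5 with boron at CH2 and copper at the benzylic carbon, the benzylic copper transmetalates to the arylpalladium iodide formed from 6 and zerovalent palladium, and reductive elimination forms the C–C bond to ring C. The closest known reaction type is the cooperative Cu/Pd enantioselective arylboration of vinylarenes with aryl iodides and B2pin2, an established entry to 2,2-diarylethyl boronates and 1,1,2-triarylethanes. No ring closes. The stereocentre is set by the chiral sulfoxide-phosphine ligand on copper in the borylcupration, where the catalyst only has to tell an aryl group from CH2Bpin, and it is carried stereospecifically through transmetalation and reductive elimination, so the two nearly identical resorcinol rings are never compared. The step needs chemoselectivity for the terminal vinyl group over the internal E-stilbene, which the much slower borylcupration of a 1,2-diaryl olefin should secure, and regioselectivity for copper at the benzylic carbon, which the aryl group on that carbon secures. The product holds no halide and cannot react on, and the methyl ethers and the stilbene are inert to the alkoxide at room temperature.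

Step 4
Reactants: 7 2-[(2S)-2-(2,4-dimethoxyphenyl)-2-{2,4-dimethoxy-5-[(E)-2-(3,5-dimethoxyphenyl)ethenyl]phenyl}ethyl]-4,4,5,5-tetramethyl-1,3,2-dioxaborolane, 8 1-bromo-3,5-dimethoxybenzene
Product: 9 1-[(1S)-1-(2,4-dimethoxyphenyl)-2-(3,5-dimethoxyphenyl)ethyl]-2,4-dimethoxy-5-[(E)-2-(3,5-dimethoxyphenyl)ethenyl]benzene
Conditions: 8 (1.3 equiv), Pd(OAc)2 (5 mol %), RuPhos (10 mol %), KOH (3 equiv), THF/H2O (10:1), 70 °C, Ar
Reagents that add atoms: none
Why: B-alkyl Suzuki-Miyaura coupling of the primary pinacol boronate with the aryl bromide should succeed because reductive elimination from the bulky biarylphosphine complex outruns β-hydride elimination, and the stereocentre, one carbon away from boron, is not touched.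

Step 5
Reactants: 9 1-[(1S)-1-(2,4-dimethoxyphenyl)-2-(3,5-dimethoxyphenyl)ethyl]-2,4-dimethoxy-5-[(E)-2-(3,5-dimethoxyphenyl)ethenyl]benzene
Product: 10 4-[(1S)-1-(2,4-dihydroxyphenyl)-2-(3,5-dihydroxyphenyl)ethyl]-6-[(E)-2-(3,5-dihydroxyphenyl)ethenyl]benzene-1,3-diol (CNP0376747.1)
Conditions: BBr3 (16 equiv), CH2Cl2, -78 to 0 °C, Ar, exclusion of light; MeOH at -78 °C, then ice water, EtOAc
Reagents that add atoms: none
Why: Lewis acid cleavage of aryl methyl ethers by BBr3 (bromide attacks each methyl group of the boron-complexed ether) should remove all eight methyl groups in one operation, and the low temperature, high dilution and cold quench are meant to keep the stilbene and the benzylic stereocentre from acid-induced ionisation.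

**Compound list**

1 | 5-bromo-2,4-dimethoxybenzaldehyde | O=Cc1cc(Br)c(OC)cc1OC | starting material
2 | diethyl (3,5-dimethoxybenzyl)phosphonate | CCOP(=O)(Cc1cc(OC)cc(OC)c1)OCC | starting material
3 | potassium salt of the carbanion of diethyl (3,5-dimethoxybenzyl)phosphonate (not isolated) | [K+].CCOP(=O)([CH-]c1cc(OC)cc(OC)c1)OCC | intermediate
4 | (E)-1-bromo-2,4-dimethoxy-5-[2-(3,5-dimethoxyphenyl)ethenyl]benzene | COc1cc(OC)cc(/C=C/c2cc(Br)c(OC)cc2OC)c1 | intermediate
5 | 1-ethenyl-2,4-dimethoxy-5-[(E)-2-(3,5-dimethoxyphenyl)ethenyl]benzene | COc1cc(OC)cc(/C=C/c2cc(C=C)c(OC)cc2OC)c1 | intermediate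
6 | 1-iodo-2,4-dimethoxybenzene | COc1ccc(I)c(OC)c1 | starting material
7 | 2-[(2S)-2-(2,4-dimethoxyphenyl)-2-{2,4-dimethoxy-5-[(E)-2-(3,5-dimethoxyphenyl)ethenyl]phenyl}ethyl]-4,4,5,5-tetramethyl-1,3,2-dioxaborolane | COc1cc(OC)cc(/C=C/c2cc([C@@H](CB3OC(C)(C)C(C)(C)O3)c3ccc(OC)cc3OC)c(OC)cc2OC)c1 | intermediate
8 | 1-bromo-3,5-dimethoxybenzene | COc1cc(Br)cc(OC)c1 | starting material
9 | 1-[(1S)-1-(2,4-dimethoxyphenyl)-2-(3,5-dimethoxyphenyl)ethyl]-2,4-dimethoxy-5-[(E)-2-(3,5-dimethoxyphenyl)ethenyl]benzene (octamethyl ether of the target) | COc1cc(OC)cc(/C=C/c2cc([C@@H](Cc3cc(OC)cc(OC)c3)c3ccc(OC)cc3OC)c(OC)cc2OC)c1 | intermediate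
10 | 4-[(1S)-1-(2,4-dihydroxyphenyl)-2-(3,5-dihydroxyphenyl)ethyl]-6-[(E)-2-(3,5-dihydroxyphenyl)ethenyl]benzene-1,3-diol | Oc1cc(O)cc(/C=C/c2cc([C@@H](Cc3cc(O)cc(O)c3)c3ccc(O)cc3O)c(O)cc2O)c1 | target

**Step count and risks**

Total step count: 5. Longest linear sequence: 5 steps (1 to 4 to 5 to 7 to 9 to 10).

Steps most likely to fail:

1. Step 3 (key arylboration). Borylcupration of the electron-rich, ortho-substituted vinylarene may be slow, so that direct borylation or homocoupling of the aryl iodide, β-hydride elimination to an alkenyl boronate, or ligand exchange between the two metals with loss of enantioselectivity takes over. Fallback, setting out from 5 and coming back at 9: a platinum-catalysed enantioselective diboration of the terminal vinyl group (Pt(dba)3, a TADDOL-derived phenylphosphonite ligand of the enantiomer that gives the R product, B2pin2, THF, 60 °C) would leave the internal stilbene alone and give the (R)-1,2-bis(pinacol boronate) F1. Only the primary boronate of F1 would then couple with bromide 8 (Pd(OAc)2, RuPhos, KOH, THF/H2O, 70 °C) to give the (R)-secondary benzylic boronate F2. A stereoretentive Suzuki-Miyaura coupling of F2 with iodide 6 (Pd2(dba)3, PPh3, Ag2O, DME, 85 °C) would install ring C with retention and arrive at (S)-9.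

2. Step 5 (global demethylation). Acid released during cleavage or quench may protonate the stilbene and start oligomerisation, ionise the triarylethane carbon with loss of configuration, or isomerise the olefin, and the free polyphenol may oxidise in air during isolation. Fallback, setting out from 9 and coming back at 10: demethylation without acid by MeMgI as a melt (160 °C, Ar), quench with aqueous NH4Cl, and acetylation of the crude, unpurified polyphenol at once (Ac2O, pyridine) would give the octaacetate F5, which is stable on silica. Ammonolysis of purified F5 (NH3, MeOH, 0 °C, Ar) would release 10 under mild conditions.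

3. Step 4 (B-alkyl Suzuki coupling). The alkylpalladium intermediate carries a doubly benzylic β-hydrogen, so β-hydride elimination to the 1,1-diarylethylene, reinsertion with partial loss of configuration, or protodeboronation may compete. Fallback, setting out from 7 and coming back at 9: a transition-metal-free boronate coupling in which 3,5-dimethoxyphenyllithium F3 (from 8, n-BuLi, THF, -78 °C) adds to the boron of 7 to give the lithium boronate complex F4. NBS (THF, -78 °C to rt) would brominate the boron-activated, doubly methoxy-activated ring of F4, trigger 1,2-migration of the alkyl group from boron to the ipso carbon, and elimination of boron and bromide would give 9 with no alkylpalladium species involved.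

**Further compounds**

F1 | step 3 | 2,2'-[(1R)-1-{2,4-dimethoxy-5-[(E)-2-(3,5-dimethoxyphenyl)ethenyl]phenyl}ethane-1,2-diyl]bis(4,4,5,5-tetramethyl-1,3,2-dioxaborolane) | COc1cc(OC)cc(/C=C/c2cc([C@@H](CB3OC(C)(C)C(C)(C)O3)B3OC(C)(C)C(C)(C)O3)c(OC)cc2OC)c1
F2 | step 3 | 2-[(1R)-1-{2,4-dimethoxy-5-[(E)-2-(3,5-dimethoxyphenyl)ethenyl]phenyl}-2-(3,5-dimethoxyphenyl)ethyl]-4,4,5,5-tetramethyl-1,3,2-dioxaborolane | COc1cc(OC)cc(/C=C/c2cc([C@@H](Cc3cc(OC)cc(OC)c3)B3OC(C)(C)C(C)(C)O3)c(OC)cc2OC)c1
F3 | step 4 | 3,5-dimethoxyphenyllithium | [Li]c1cc(OC)cc(OC)c1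
F4 | step 4 | lithium (S)-configured boronate complex of 7 with a 3,5-dimethoxyphenyl group on boron | [Li+].COc1cc(OC)cc(/C=C/c2cc([C@@H](C[B-]3(c4cc(OC)cc(OC)c4)OC(C)(C)C(C)(C)O3)c3ccc(OC)cc3OC)c(OC)cc2OC)c1
F5 | step 5 | octaacetate of 10, (S,E)-configured | CC(=O)Oc1cc(OC(C)=O)cc(/C=C/c2cc([C@@H](Cc3cc(OC(C)=O)cc(OC(C)=O)c3)c3ccc(OC(C)=O)cc3OC(C)=O)c(OC(C)=O)cc2OC(C)=O)c1
A1 | direct plan | (E)-2-[3,5-bis(triisopropylsilyloxy)styryl]-5-(triisopropylsilyloxy)phenol | Oc1cc(O[Si](C(C)C)(C(C)C)C(C)C)ccc1/C=C/c1cc(O[Si](C(C)C)(C(C)C)C(C)C)cc(O[Si](C(C)C)(C(C)C)C(C)C)c1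
A2 | direct plan | 4-bromoresorcinol | Oc1ccc(Br)c(O)c1
A3 | direct plan | (S)-4-bromo-6-{2-[3,5-bis(triisopropylsilyloxy)phenyl]-1-[2-hydroxy-4-(triisopropylsilyloxy)phenyl]ethyl}benzene-1,3-diol | Brc1cc([C@@H](Cc2cc(O[Si](C(C)C)(C(C)C)C(C)C)cc(O[Si](C(C)C)(C(C)C)C(C)C)c2)c2ccc(O[Si](C(C)C)(C(C)C)C(C)C)cc2O)c(O)cc1O
A4 | direct plan | 3,5-bis(triisopropylsilyloxy)styrene | C=Cc1cc(O[Si](C(C)C)(C(C)C)C(C)C)cc(O[Si](C(C)C)(C(C)C)C(C)C)c1
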